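**Retrosynthetic overview**
- Ring B (the lactone) is closed last: a secondary alcohol attacks an acetonide-masked salicylate (a benzodioxinone) and expels acetone.
- Ring A (the arene) is closed before it by an intramolecular aldol condensation and aromatisation of a diketo-dioxinone, which leaves only the future 6-OH free for methylation.
- The diketo-dioxinone comes from a Claisen condensation of a keto-dioxinone dianion (fragment 3) with a C14 bis-silyloxy Weinreb amide.
- The Weinreb amide comes from cross-metathesis and hydrogenation of a C7 alkene carrying the 3R centre (fragment 1) with a C9 alkene carrying the S carbinol (fragment 2).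
- Fragment 1 gets its stereocentre by Noyori hydrogenation; fragment 2 gets its stereocentre from (S)-epichlorohydrin.

Assumption: the target is read from the SMILES as (3R) at the lactone carbon and (6S) in the side chain; small commodity reagents are not numbered, and LiN(i-Pr)2 and LiN(SiMe3)2 are bought as solutions. TBS = tert-butyldimethylsilyl.

**Route**

Step 1
Reactants: 1 methyl acetoacetate
Product: 3 methyl 3-oxohept-6-enoate, via acetoacetate dianion 2 (not isolated)
Conditions: NaH, THF, 0 °C; n-BuLi, 0 °C; allyl bromide, 0 °C → rt; aq. HCl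
Reagents that add atoms: allyl bromide, C=CCBr
Why: Weiler dianion alkylation, in which the terminal carbanion formed last is the most nucleophilic site and is the only one alkylated.

Step 2
Reactants: 3 methyl 3-oxohept-6-enoate
Product: 4 methyl (3R)-3-hydroxyhept-6-enoate
Conditions: H2 (4 bar), RuCl2[(R)-BINAP] (0.5 mol%), MeOH, 60 °C, stopped at full ketone conversion
Reagents that add atoms: none
Why: Noyori asymmetric hydrogenation of the chelating β-keto ester, where the (R)-BINAP ligand delivers hydride to one face to set the 3R carbinol and the isolated alkene is not reduced at this pressure.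

Step 3
Reactants: 4 methyl (3R)-3-hydroxyhept-6-enoate
Product: 5 (3R)-3-hydroxy-N-methoxy-N-methylhept-6-enamide
Conditions: MeNHOMe·HCl (2 equiv), i-PrMgCl (5 equiv), THF, −20 → 0 °C; aq. NH4Cl
Reagents that add atoms: N,O-dimethylhydroxylamine hydrochloride, Cl.CNOC
Why: Weinreb amidation of the ester by the magnesium amide, with the β-alkoxide formed first suppressing elimination and retro-aldol, so C3 is untouched.

Step 4
Reactants: 5 (3R)-3-hydroxy-N-methoxy-N-methylhept-6-enamide
Product: 6 (3R)-3-(tert-butyldimethylsilyloxy)-N-methoxy-N-methylhept-6-enamide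
Conditions: TBSCl, imidazole, DMF, rt
Reagents that add atoms: tert-butyldimethylsilyl chloride, CC(C)(C)[Si](C)(C)Cl
Why: Standard imidazole-promoted silylation of a secondary alcohol, which does not touch the stereocentre.

Step 5
Reactants: 7 (S)-epichlorohydrin
Product: 8 (2S)-1-chloroheptan-2-ol
Conditions: n-BuMgCl (1.2 equiv), CuBr·SMe2 (5 mol%), THF, −40 → −20 °C; aq. NH4Cl
Reagents that add atoms: n-butylmagnesium chloride, CCCC[Mg]Cl
Why: Copper-catalysed Grignard opening of the epoxide at its unsubstituted carbon (SN2), so the stereocentre is not involved and S is carried over.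

Step 6
Reactants: 8 (2S)-1-chloroheptan-2-ol
Product: 9 (2S)-2-pentyloxirane, also called (S)-1,2-epoxyheptane
Conditions: powdered NaOH, Et2O, 0 °C → rt
Reagents that add atoms: none
Why: Intramolecular Williamson ring closure at the CH2Cl carbon, which leaves the C–O bond at the stereocentre intact and gives the S epoxide.

Step 7
Reactants: 9 (2S)-2-pentyloxirane
Product: 10 (4S)-non-1-en-4-ol
Conditions: CH2=CHMgBr (1.5 equiv), CuBr·SMe2 (10 mol%), THF, −30 → 0 °C; aq. NH4Cl
Reagents that add atoms: vinylmagnesium bromide, C=C[Mg]Br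
Why: Copper-catalysed vinyl Grignard opening at the terminal epoxide carbon, which keeps the configured C–O bond and gives the 4S homoallylic alcohol.

Step 8
Reactants: 10 (4S)-non-1-en-4-ol
Product: 11 (4S)-4-(tert-butyldimethylsilyloxy)non-1-ene
Conditions: TBSCl, imidazole, DMF, rt
Reagents that add atoms: tert-butyldimethylsilyl chloride, CC(C)(C)[Si](C)(C)Cl
Why: Standard silylation of the secondary alcohol with retention at the stereocentre.

Step 9
Reactants: 6 (3R)-3-(tert-butyldimethylsilyloxy)-N-methoxy-N-methylhept-6-enamide; 11 (4S)-4-(tert-butyldimethylsilyloxy)non-1-ene (3 equiv)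
Product: 13 (3R,9S)-3,9-bis(tert-butyldimethylsilyloxy)-N-methoxy-N-methyltetradecanamide, via tetradec-6-enamide 12 (not isolated)
Conditions: second-generation Grubbs catalyst RuCl2(H2IMes)(PCy3)(=CHPh) (5 mol%), CH2Cl2, 40 °C; solvent swap to EtOAc; H2 (1 atm), 10% Pd/C, rt
Reagents that add atoms: none
Why: Olefin cross-metathesis with loss of ethylene, driven for 6 by the excess of the cheaper partner, then hydrogenation of the E/Z alkene; both stereocentres are remote and untouched, and the saturated homodimers separate easily by polarity.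

Step 10
Reactants: 14 2,2,6-trimethyl-4H-1,3-dioxin-4-one
Product: 16 2,2-dimethyl-6-(2-oxopropyl)-4H-1,3-dioxin-4-one, via lithium dienolate 15 (not isolated)
Conditions: LiN(SiMe3)2 (1.0 M in THF), THF, −78 °C; AcCl (0.5 equiv), −78 → −20 °C; 1 M HCl
Reagents that add atoms: acetyl chloride, CC(=O)Cl
Why: Claisen-type C-acylation of the vinylogous ester dienolate at its methyl-derived terminus, run with two equivalents of enolate because the more acidic product is deprotonated as it forms.

Step 11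
Reactants: 16 2,2-dimethyl-6-(2-oxopropyl)-4H-1,3-dioxin-4-one (2.5 equiv); 13 (3R,9S)-3,9-bis(tert-butyldimethylsilyloxy)-N-methoxy-N-methyltetradecanamide
Product: 18 6-[(6R,12S)-6,12-bis(tert-butyldimethylsilyloxy)-2,4-dioxoheptadecyl]-2,2-dimethyl-4H-1,3-dioxin-4-one, via keto-dioxinone dianion 17 (not isolated)
Conditions: LiN(i-Pr)2 (5 equiv), THF, −78 °C, 1 h; then 13, −78 → −30 °C; aq. NH4Cl
Reagents that add atoms: none
Why: Crossed Claisen condensation in which the dianion reacts at its terminal carbon with the Weinreb amide, whose chelated tetrahedral intermediate prevents over-addition; neither silyloxy stereocentre is touched.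

Step 12
Reactants: 18 6-[(6R,12S)-6,12-bis(tert-butyldimethylsilyloxy)-2,4-dioxoheptadecyl]-2,2-dimethyl-4H-1,3-dioxin-4-one
Product: 20 5-[(2R,8S)-2,8-bis(tert-butyldimethylsilyloxy)tridecyl]-7-hydroxy-2,2-dimethyl-4H-1,3-benzodioxin-4-one, via aldol adduct 19 (not isolated)
Conditions: Et3N (3 equiv), CH2Cl2, rt
Reagents that add atoms: none
Why: Biomimetic intramolecular aldol condensation in which C5 of the dioxinone adds to the distal ketone to close six-membered ring A, and loss of water with enolisation aromatises it to the acetonide-masked resorcylate.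

Step 13
Reactants: 20 5-[(2R,8S)-2,8-bis(tert-butyldimethylsilyloxy)tridecyl]-7-hydroxy-2,2-dimethyl-4H-1,3-benzodioxin-4-one
Product: 21 5-[(2R,8S)-2,8-bis(tert-butyldimethylsilyloxy)tridecyl]-7-methoxy-2,2-dimethyl-4H-1,3-benzodioxin-4-one
Conditions: MeI (1.5 equiv), K2CO3 (2 equiv), acetone, rt
Reagents that add atoms: iodomethane, CI
Why: Williamson etherification of the only free phenol, the other being locked in the acetonide, so the regiochemistry is unambiguous.

Step 14
Reactants: 21 5-[(2R,8S)-2,8-bis(tert-butyldimethylsilyloxy)tridecyl]-7-methoxy-2,2-dimethyl-4H-1,3-benzodioxin-4-one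
Product: 23 (3R)-8-hydroxy-3-[(6S)-6-hydroxyundecyl]-6-methoxy-3,4-dihydro-1H-isochromen-1-one, via diol benzodioxinone 22 (not isolated)
Conditions: HCl (1.25 M in MeOH), 0 °C → rt, then 40 °C
Reagents that add atoms: none
Why: Acidic methanolysis removes both silyl ethers, and the freed 2-hydroxyl then closes ring B by intramolecular transesterification with loss of acetone; only O–Si and acyl C–O bonds break, so both carbinol configurations are retained.

**Compound list**
1 | methyl acetoacetate | CC(=O)CC(=O)OC | starting material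
2 | sodium lithium dianion of methyl acetoacetate | [Na+].[Li+].C=C([O-])C=C([O-])OC | intermediate
3 | methyl 3-oxohept-6-enoate | C=CCCC(=O)CC(=O)OC | intermediate
4 | methyl (3R)-3-hydroxyhept-6-enoate | C=CCC[C@@H](O)CC(=O)OC | intermediate
5 | (3R)-3-hydroxy-N-methoxy-N-methylhept-6-enamide | C=CCC[C@@H](O)CC(=O)N(C)OC | intermediate
6 | (3R)-3-(tert-butyldimethylsilyloxy)-N-methoxy-N-methylhept-6-enamide | C=CCC[C@@H](O[Si](C)(C)C(C)(C)C)CC(=O)N(C)OC | intermediate
7 | (S)-epichlorohydrin, (2S)-2-(chloromethyl)oxirane | ClC[C@@H]1CO1 | starting material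
8 | (2S)-1-chloroheptan-2-ol | CCCCC[C@H](O)CCl | intermediate
9 | (2S)-2-pentyloxirane | CCCCC[C@H]1CO1 | intermediate
10 | (4S)-non-1-en-4-ol | CCCCC[C@H](O)CC=C | intermediate
11 | (4S)-4-(tert-butyldimethylsilyloxy)non-1-ene | CCCCC[C@H](O[Si](C)(C)C(C)(C)C)CC=C | intermediate
12 | (3R,9S)-3,9-bis(tert-butyldimethylsilyloxy)-N-methoxy-N-methyltetradec-6-enamide, E/Z mixture | CCCCC[C@H](O[Si](C)(C)C(C)(C)C)CC=CCC[C@@H](O[Si](C)(C)C(C)(C)C)CC(=O)N(C)OC | intermediate
13 | (3R,9S)-3,9-bis(tert-butyldimethylsilyloxy)-N-methoxy-N-methyltetradecanamide | CCCCC[C@H](O[Si](C)(C)C(C)(C)C)CCCCC[C@@H](O[Si](C)(C)C(C)(C)C)CC(=O)N(C)OC | intermediate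
14 | 2,2,6-trimethyl-4H-1,3-dioxin-4-one | CC1=CC(=O)OC(C)(C)O1 | starting material
15 | lithium dienolate of 14 (6-methylene form) | [Li+].C=C1C=C([O-])OC(C)(C)O1 | intermediate
16 | 2,2-dimethyl-6-(2-oxopropyl)-4H-1,3-dioxin-4-one | CC(=O)CC1=CC(=O)OC(C)(C)O1 | intermediate
17 | dilithium dianion of 16 | [Li+].[Li+].C=C([O-])C=C1C=C([O-])OC(C)(C)O1 | intermediate
18 | 6-[(6R,12S)-6,12-bis(tert-butyldimethylsilyloxy)-2,4-dioxoheptadecyl]-2,2-dimethyl-4H-1,3-dioxin-4-one | CCCCC[C@H](O[Si](C)(C)C(C)(C)C)CCCCC[C@@H](O[Si](C)(C)C(C)(C)C)CC(=O)CC(=O)CC1=CC(=O)OC(C)(C)O1 | intermediate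
19 | 5-[(2R,8S)-2,8-bis(tert-butyldimethylsilyloxy)tridecyl]-5-hydroxy-2,2-dimethyl-5,6-dihydro-4H-1,3-benzodioxine-4,7(8H)-dione, both C5 epimers | CCCCC[C@H](O[Si](C)(C)C(C)(C)C)CCCCC[C@@H](O[Si](C)(C)C(C)(C)C)CC1(O)CC(=O)CC2=C1C(=O)OC(C)(C)O2 | intermediate
20 | 5-[(2R,8S)-2,8-bis(tert-butyldimethylsilyloxy)tridecyl]-7-hydroxy-2,2-dimethyl-4H-1,3-benzodioxin-4-one | CCCCC[C@H](O[Si](C)(C)C(C)(C)C)CCCCC[C@@H](O[Si](C)(C)C(C)(C)C)Cc1cc(O)cc2OC(C)(C)OC(=O)c12 | intermediate
21 | 5-[(2R,8S)-2,8-bis(tert-butyldimethylsilyloxy)tridecyl]-7-methoxy-2,2-dimethyl-4H-1,3-benzodioxin-4-one | CCCCC[C@H](O[Si](C)(C)C(C)(C)C)CCCCC[C@@H](O[Si](C)(C)C(C)(C)C)Cc1cc(OC)cc2OC(C)(C)OC(=O)c12 | intermediate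
22 | 5-[(2R,8S)-2,8-dihydroxytridecyl]-7-methoxy-2,2-dimethyl-4H-1,3-benzodioxin-4-one | CCCCC[C@H](O)CCCCC[C@@H](O)Cc1cc(OC)cc2OC(C)(C)OC(=O)c12 | intermediate
23 | (3R)-8-hydroxy-3-[(6S)-6-hydroxyundecyl]-6-methoxy-3,4-dihydro-1H-isochromen-1-one | CCCCC[C@H](O)CCCCC[C@@H]1Cc2cc(OC)cc(O)c2C(=O)O1 | target

**Step count**
Total: 14 steps. Longest linear sequence: 9 steps (1, 2, 3, 4, 9, 11, 12, 13, 14; the branch 5, 6, 7, 8, 9, 11, 12, 13, 14 is equally long), which is 9/14 = 0.64 of the total.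

**Three steps most likely to fail**

Step 9 (cross-metathesis of two terminal alkenes is statistical and may give mainly homodimers). The fallback replaces metathesis by a Julia–Kocienski olefination; it sets out from 6 and 11 and comes back at 12, then 13. Ozonolysis of 6 (O3, CH2Cl2, −78 °C; PPh3) gives (3R)-3-(tert-butyldimethylsilyloxy)-N-methoxy-N-methyl-6-oxohexanamide F1. Ozonolysis of 11 with NaBH4 work-up gives (3S)-3-(tert-butyldimethylsilyloxy)octan-1-ol F2. Mitsunobu thioetherification of F2 with 1-phenyl-1H-tetrazole-5-thiol (PPh3, DIAD, THF) gives 5-{[(3S)-3-(tert-butyldimethylsilyloxy)octyl]sulfanyl}-1-phenyl-1H-tetrazole F3, and mCPBA (NaHCO3, CH2Cl2) oxidises it to 5-{[(3S)-3-(tert-butyldimethylsilyloxy)octyl]sulfonyl}-1-phenyl-1H-tetrazole F4. Deprotonation of F4 with KN(SiMe3)2 (THF, −78 °C) in the presence of F1 gives alkene 12, now isolated, and H2 over 10% Pd/C returns 13.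

Step 11 (the β-silyloxy Weinreb amide may be deprotonated and eliminate, or acylate sluggishly). The fallback replaces the Claisen condensation by aldol addition and oxidation; it sets out from 13 and comes back at 18. i-Bu2AlH (THF, −78 °C) reduces 13 to (3R,9S)-3,9-bis(tert-butyldimethylsilyloxy)tetradecanal F5. Dianion 17, made from 16 as before, adds to F5 at −78 °C to give 6-[(6R,12S)-6,12-bis(tert-butyldimethylsilyloxy)-4-hydroxy-2-oxoheptadecyl]-2,2-dimethyl-4H-1,3-dioxin-4-one F6 as a mixture of carbinol epimers. Dess–Martin periodinane (NaHCO3, CH2Cl2, 0 °C) oxidises F6 to 18.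

Step 12 (the dioxinone-mode aldol may be slow, or lose the β-silyloxy group, or give pyranone side products). The fallback aromatises in the open-chain ester series; it sets out from 18 and comes back at 23.
- Heating 18 with MeOH in toluene at 110 °C expels acetone, and the acylketene is trapped as methyl (9R,15S)-9,15-bis(tert-butyldimethylsilyloxy)-3,5,7-trioxoicosanoate F7.
- Cs2CO3 in MeOH and then AcOH effects the intramolecular aldol condensation to methyl 2-[(2R,8S)-2,8-bis(tert-butyldimethylsilyloxy)tridecyl]-4,6-dihydroxybenzoate F8.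
- HCl in MeOH removes the silyl groups and lactonises to (3R)-6,8-dihydroxy-3-[(6S)-6-hydroxyundecyl]-3,4-dihydro-1H-isochromen-1-one F9.
- MeI (1.05 equiv) with K2CO3 in acetone methylates the non-chelated 6-OH selectively to give 23.

**Further compounds**
F1 | step 9 | (3R)-3-(tert-butyldimethylsilyloxy)-N-methoxy-N-methyl-6-oxohexanamide | O=CCC[C@@H](O[Si](C)(C)C(C)(C)C)CC(=O)N(C)OC
F2 | step 9 | (3S)-3-(tert-butyldimethylsilyloxy)octan-1-ol | CCCCC[C@H](O[Si](C)(C)C(C)(C)C)CCO
F3 | step 9 | 5-{[(3S)-3-(tert-butyldimethylsilyloxy)octyl]sulfanyl}-1-phenyl-1H-tetrazole | CCCCC[C@H](O[Si](C)(C)C(C)(C)C)CCSc1nnnn1-c1ccccc1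
F4 | step 9 | 5-{[(3S)-3-(tert-butyldimethylsilyloxy)octyl]sulfonyl}-1-phenyl-1H-tetrazole | CCCCC[C@H](O[Si](C)(C)C(C)(C)C)CCS(=O)(=O)c1nnnn1-c1ccccc1
F5 | step 11 | (3R,9S)-3,9-bis(tert-butyldimethylsilyloxy)tetradecanal | CCCCC[C@H](O[Si](C)(C)C(C)(C)C)CCCCC[C@@H](O[Si](C)(C)C(C)(C)C)CC=O
F6 | step 11 | 6-[(6R,12S)-6,12-bis(tert-butyldimethylsilyloxy)-4-hydroxy-2-oxoheptadecyl]-2,2-dimethyl-4H-1,3-dioxin-4-one, both C4 epimers | CCCCC[C@H](O[Si](C)(C)C(C)(C)C)CCCCC[C@@H](O[Si](C)(C)C(C)(C)C)CC(O)CC(=O)CC1=CC(=O)OC(C)(C)O1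
F7 | step 12 | methyl (9R,15S)-9,15-bis(tert-butyldimethylsilyloxy)-3,5,7-trioxoicosanoate | CCCCC[C@H](O[Si](C)(C)C(C)(C)C)CCCCC[C@@H](O[Si](C)(C)C(C)(C)C)CC(=O)CC(=O)CC(=O)CC(=O)OC
F8 | step 12 | methyl 2-[(2R,8S)-2,8-bis(tert-butyldimethylsilyloxy)tridecyl]-4,6-dihydroxybenzoate | CCCCC[C@H](O[Si](C)(C)C(C)(C)C)CCCCC[C@@H](O[Si](C)(C)C(C)(C)C)Cc1cc(O)cc(O)c1C(=O)OC
F9 | step 12 | (3R)-6,8-dihydroxy-3-[(6S)-6-hydroxyundecyl]-3,4-dihydro-1H-isochromen-1-one | CCCCC[C@H](O)CCCCC[C@@H]1Cc2cc(O)cc(O)c2C(=O)O1
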